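**Plan**

- Retrosynthesis: the methylidene goes back to a ketone and the ring-B Br/Cl pair to a trisubstituted alkene. Ring B is then cut by a retro-Diels–Alder (isoprene) to (S)-4-bromo-3,3-dimethyl-2-methylidenecyclohexanone.
- Ring A is cut at its CH2–C(=CH2) bond and at its CMe2–C(spiro) bond by a retro-[4+2], giving a 2-silyloxy diene and 1-(phenylsulfonyl)allene.
- Enabling feature: in ring A the C–Br carbon and the methylidene carbon are 1,4-related, and the CMe2 carbon is next to the spiro carbon. This is the para pattern of an oxygenated diene with an acceptor dienophile, and the spiro carbon, which still needs two ring-B bonds, can enter as the sp carbon of an allene.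
- Forward: ring A (step 4), C–Br, enone unveiling, ring B by a second Diels–Alder, ring-B halogens via an epoxide, methylidene last.
- Stereochemistry: C–Br by CBS reduction then Appel inversion; the spiro centre by diene approach anti to the axial methyl of the Br-equatorial chair; C–Cl and tertiary C–Br by face-selective epoxidation, trans-diaxial chloride opening and retentive bromide entry.

Key step: step 4

Assumption: 4-methylpent-1-en-3-ol, phenyl propargyl sulfone and isoprene are taken as commercial.

**Route**

Step 1
Reactants: 1 4-methylpent-1-en-3-ol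
Product: 2 4-methylpent-1-en-3-one
Conditions: IBX, EtOAc, 75 °C; filter, distil
Reagents that add atoms: none
Why: Oxidation of a secondary allylic alcohol with IBX should give the vinyl ketone without touching the alkene, and no stereocentre remains.

Step 2
Reactants: 2 4-methylpent-1-en-3-one
Product: 3 tert-butyl(dimethyl)[(4-methylpenta-1,3-dien-3-yl)oxy]silane
Conditions: TBSOTf, Et3N, Et2O, 0 °C
Reagents that add atoms: tert-butyldimethylsilyl trifluoromethanesulfonate, CC(C)(C)[Si](C)(C)OS(=O)(=O)C(F)(F)F
Why: Soft enolisation and O-silylation (silyl enol ether formation) can only take the isopropyl C–H, so the cross-conjugated 2-silyloxy diene with a CMe2 terminus should form.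

Step 3
Reactants: 4 (prop-2-yn-1-ylsulfonyl)benzene
Product: 5 (propa-1,2-dien-1-ylsulfonyl)benzene
Conditions: basic Al2O3, CH2Cl2, 23 °C
Reagents that add atoms: none
Why: Base-surface prototropic propargyl-to-allenyl isomerisation of a propargylic sulfone is a known, mild way to the allenyl sulfone.

Step 4
Reactants: 3 tert-butyl(dimethyl)[(4-methylpenta-1,3-dien-3-yl)oxy]silane; 5 (propa-1,2-dien-1-ylsulfonyl)benzene
Product: 7 rac-4-(benzenesulfonyl)-2,2-dimethyl-3-methylidenecyclohexan-1-one, via silyl enol ether cycloadduct 6 (not isolated)
Conditions: PhMe, BHT (cat.), 100 °C, sealed tube; then 2 M HCl, THF, 23 °C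
Reagents that add atoms: none
Why: Normal-demand Diels–Alder reaction in which the 2-silyloxy diene, whose HOMO is largest at the CMe2 terminus, bonds through that terminus to the unhindered central sp carbon of the sulfonylallene in an asynchronous transition state while the CH2 terminus closes onto the sulfonyl-bearing carbon. The closest known reaction type is the [4+2] cycloaddition of 2-silyloxy dienes with 1-sulfonylallenes at the sulfone-conjugated π bond, which leaves the distal π bond as an exocyclic methylidene. Ring A closes in one [4+2] event (two σ bonds, six-membered ring), and aqueous acid then turns the silyl enol ether into the ketone that marks the future C–Br carbon. The only new stereocentre, the sulfonyl-bearing carbon, is formed without control and needs none, because it becomes a carbonyl carbon in step 7 and is sp2 in the target. The step needs para regioselectivity (silyloxy carbon 1,4 to the sulfonyl carbon) and site selectivity for the α,β π bond of the allene; the donor oxygen on the diene and the sulfone on the allene secure both. The hindered CMe2 terminus should be tolerated because it meets an sp carbon and not a fully substituted one.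

Step 5
Reactants: 7 rac-4-(benzenesulfonyl)-2,2-dimethyl-3-methylidenecyclohexan-1-one
Product: 8 (1R)-4-(benzenesulfonyl)-2,2-dimethyl-3-methylidenecyclohexan-1-ol (both C4 epimers)
Conditions: (S)-2-methyl-CBS-oxazaborolidine (0.2 equiv), catecholborane, PhMe, −78 → −40 °C
Reagents that add atoms: none
Why: Corey–Bakshi–Shibata reduction should differentiate the quaternary (large) from the methylene (small) flank and give the (R)-carbinol with the (S)-catalyst in both epimeric series, and catecholborane spares the 1,1-disubstituted alkene.

Step 6
Reactants: 8 (1R)-4-(benzenesulfonyl)-2,2-dimethyl-3-methylidenecyclohexan-1-ol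
Product: 9 {[(4S)-4-bromo-3,3-dimethyl-2-methylidenecyclohexyl]sulfonyl}benzene (both C1 epimers)
Conditions: CBr4, PPh3, 2,6-lutidine, CH2Cl2, 0 → 23 °C
Reagents that add atoms: tetrabromomethane, BrC(Br)(Br)Br
Why: Appel reaction, in which bromide displaces the alkoxyphosphonium group by SN2 with inversion, should give the (S)-bromide, as known for secondary cyclohexanols flanked by a gem-dimethyl carbon.

Step 7
Reactants: 9 {[(4S)-4-bromo-3,3-dimethyl-2-methylidenecyclohexyl]sulfonyl}benzene
Product: 10 (4S)-4-bromo-3,3-dimethyl-2-methylidenecyclohexan-1-one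
Conditions: LiN(SiMe3)2 (1.1 equiv), THF, −78 °C; Me3SiOOSiMe3, −78 → −20 °C; aq. NH4Cl
Reagents that add atoms: bis(trimethylsilyl) peroxide, C[Si](C)(C)OO[Si](C)(C)C
Why: Oxidative desulfonylation, in which the allylic α-sulfonyl carbanion is oxygenated at the α-carbon and the α-silyloxy sulfone collapses with loss of sulfinate, should converge both epimers to the enone while the low temperature and the equatorial C–Br disfavour E2.

Step 8
Reactants: 10 (4S)-4-bromo-3,3-dimethyl-2-methylidenecyclohexan-1-one; 11 isoprene
Product: 12 (2S,6R)-2-bromo-1,1,9-trimethylspiro[5.5]undec-8-en-5-one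
Conditions: isoprene (10 equiv), Me2AlCl (0.3 equiv), CH2Cl2, −78 → −30 °C
Reagents that add atoms: none
Why: Lewis-acid-catalysed Diels–Alder reaction of a 2-methylidene ketone with isoprene should give the para adduct (methyl 1,4 to the spiro carbon), and the diene should add anti to the axial methyl of the chair with equatorial bromine, so the new ring bond at the spiro carbon ends trans to Br.

Step 9
Reactants: 12 (2S,6R)-2-bromo-1,1,9-trimethylspiro[5.5]undec-8-en-5-one
Product: 13 (2S,6R,8S,9R)-2-bromo-8,9-epoxy-1,1,9-trimethylspiro[5.5]undecan-5-one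
Conditions: mCPBA, NaHCO3, CH2Cl2, 0 °C
Reagents that add atoms: 3-chloroperbenzoic acid, OOC(=O)c1cccc(Cl)c1
Why: Prilezhaev epoxidation of the trisubstituted alkene should outrun Baeyer–Villiger oxidation of the hindered ketone and take the face anti to the axial carbonyl-bearing arm at the spiro carbon (the CMe2 carbon being equatorial on ring B), which sets C8 and C9.

Step 10
Reactants: 13 (2S,6R,8S,9R)-2-bromo-8,9-epoxy-1,1,9-trimethylspiro[5.5]undecan-5-one
Product: 14 (2S,6R,8R,9R)-2-bromo-8-chloro-9-hydroxy-1,1,9-trimethylspiro[5.5]undecan-5-one
Conditions: Li2CuCl4 (2 equiv), THF, 23 °C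
Reagents that add atoms: dilithium tetrachlorocuprate, [Li+].[Li+].[Cu+2].[Cl-].[Cl-].[Cl-].[Cl-]
Why: Nucleophilic epoxide opening by chloride should occur at the secondary carbon with inversion and in the trans-diaxial (Fürst–Plattner) sense, giving axial Cl at C8 and leaving the tertiary axial alcohol.

Step 11
Reactants: 14 (2S,6R,8R,9R)-2-bromo-8-chloro-9-hydroxy-1,1,9-trimethylspiro[5.5]undecan-5-one
Product: 15 (2S,6R,8R,9R)-2,9-dibromo-8-chloro-1,1,9-trimethylspiro[5.5]undecan-5-one
Conditions: Me3SiBr (3 equiv), CH2Cl2, −20 → 0 °C
Reagents that add atoms: bromotrimethylsilane, C[Si](C)(C)Br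
Why: SN1-type substitution of the tertiary alcohol should proceed with retention, because the anti-periplanar axial chlorine bridges the cation and bromide then enters axially at the tertiary carbon from the face the oxygen left.

Step 12
Reactants: 15 (2S,6R,8R,9R)-2,9-dibromo-8-chloro-1,1,9-trimethylspiro[5.5]undecan-5-one
Product: 16 (2S,6S,8R,9R)-2,9-dibromo-8-chloro-1,1,9-trimethyl-5-methylidenespiro[5.5]undecane
Conditions: Cp2TiMe2 (3 equiv), PhMe/THF, 65 °C, dark
Reagents that add atoms: dimethyltitanocene, C[Ti](C)(C1C=CC=C1)C1C=CC=C1
Why: Petasis methylenation by the non-basic titanium methylidene should convert the hindered ketone into the methylidene without E2 of the halides and without touching any stereocentre.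

**Compound list**

1 | 4-methylpent-1-en-3-ol | C=CC(O)C(C)C | starting material
2 | 4-methylpent-1-en-3-one | C=CC(=O)C(C)C | intermediate
3 | tert-butyl(dimethyl)[(4-methylpenta-1,3-dien-3-yl)oxy]silane | C=CC(O[Si](C)(C)C(C)(C)C)=C(C)C | intermediate
4 | (prop-2-yn-1-ylsulfonyl)benzene (phenyl propargyl sulfone) | C#CCS(=O)(=O)c1ccccc1 | starting material
5 | (propa-1,2-dien-1-ylsulfonyl)benzene | C=C=CS(=O)(=O)c1ccccc1 | intermediate
6 | {[4-(benzenesulfonyl)-6,6-dimethyl-5-methylidenecyclohex-1-en-1-yl]oxy}(tert-butyl)dimethylsilane, racemic | C=C1C(S(=O)(=O)c2ccccc2)CC=C(O[Si](C)(C)C(C)(C)C)C1(C)C | intermediate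
7 | rac-4-(benzenesulfonyl)-2,2-dimethyl-3-methylidenecyclohexan-1-one | C=C1C(S(=O)(=O)c2ccccc2)CCC(=O)C1(C)C | intermediate
8 | (1R)-4-(benzenesulfonyl)-2,2-dimethyl-3-methylidenecyclohexan-1-ol, both C4 epimers | C=C1C(S(=O)(=O)c2ccccc2)CC[C@@H](O)C1(C)C | intermediate
9 | {[(4S)-4-bromo-3,3-dimethyl-2-methylidenecyclohexyl]sulfonyl}benzene, both C1 epimers | C=C1C(S(=O)(=O)c2ccccc2)CC[C@H](Br)C1(C)C | intermediate
10 | (4S)-4-bromo-3,3-dimethyl-2-methylidenecyclohexan-1-one | C=C1C(=O)CC[C@H](Br)C1(C)C | intermediate
11 | isoprene (2-methylbuta-1,3-diene) | C=CC(C)=C | starting material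
12 | (2S,6R)-2-bromo-1,1,9-trimethylspiro[5.5]undec-8-en-5-one | O=C1CC[C@H](Br)C(C)(C)[C@]12CCC(C)=CC2 | intermediate
13 | (2S,6R,8S,9R)-2-bromo-8,9-epoxy-1,1,9-trimethylspiro[5.5]undecan-5-one (oxirane oxygen on the ring-B face of the CMe2 carbon) | O=C1CC[C@H](Br)C(C)(C)[C@]12CC[C@@]3(C)O[C@H]3C2 | intermediate
14 | (2S,6R,8R,9R)-2-bromo-8-chloro-9-hydroxy-1,1,9-trimethylspiro[5.5]undecan-5-one | O=C1CC[C@H](Br)C(C)(C)[C@]12CC[C@@](C)(O)[C@H](Cl)C2 | intermediate
15 | (2S,6R,8R,9R)-2,9-dibromo-8-chloro-1,1,9-trimethylspiro[5.5]undecan-5-one | O=C1CC[C@H](Br)C(C)(C)[C@]12CC[C@@](C)(Br)[C@H](Cl)C2 | intermediate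
16 | (2S,6S,8R,9R)-2,9-dibromo-8-chloro-1,1,9-trimethyl-5-methylidenespiro[5.5]undecane | C=C1CC[C@H](Br)C(C)(C)[C@]12CC[C@@](C)(Br)[C@H](Cl)C2 | target

Total step count: 12
Longest linear sequence: 11 steps (steps 1, 2 and 4 to 12; step 3 is a one-step branch)

**Steps most likely to fail**

Step 6. The neopentylic alkoxyphosphonium ion may ionise instead of being displaced, and then methyl migration towards an allylic cation or elimination would take over from inversion. The fallback changes the order so that the displacement is run on an electron-poor enone, in which such a cation is disfavoured. It sets out from 8: deprotonation with LiN(SiMe3)2 (2.2 equiv) and oxygenation with Me3SiOOSiMe3, followed by acidic work-up, should give (4R)-4-hydroxy-3,3-dimethyl-2-methylidenecyclohexan-1-one F2. Tf2O and pyridine at −40 °C should then give (1R)-2,2-dimethyl-3-methylidene-4-oxocyclohexyl trifluoromethanesulfonate F3, and Bu4NBr in toluene at 0 °C should displace the sulfonate with inversion. The fallback comes back to the route at 10.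

Step 4. The diene may fail to reach its s-cis form fast enough, and a stepwise zwitterionic path could then end in [2+2] closure or in silyl loss to an open-chain adduct. The fallback makes the two bonds one after the other by anionic chemistry. It sets out from 3 and 5: Bu4N[Ph3SiF2] in THF at −78 °C should free the enolate, which adds to the central allene carbon and gives, after protonation, 6-(benzenesulfonyl)-4,4-dimethyl-5-methylidenehex-1-en-3-one F1. DBU in MeCN should then close the ring by intramolecular 6-endo Michael addition of the sulfonyl carbanion onto the vinyl ketone. The fallback comes back at 7.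

Step 11. Ionisation of the β-chloro tertiary alcohol may lead to E1 elimination or hydride shift instead of bromide capture, with loss of the tertiary centre. The fallback avoids the alcohol altogether. It sets out from 12 and uses direct anti addition of BrCl (Bu4NBrCl2, CH2Cl2, −78 → 0 °C): the bromonium ion should form on the face anti to the axial arm and be opened trans-diaxially by chloride at the secondary carbon. This comes back to the route at 15 and bypasses 13 and 14. No compound outside the list is made (entry F0), but the Markovnikov regioisomer is the expected contaminant.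

Further compounds
F1 | step 4 | 6-(benzenesulfonyl)-4,4-dimethyl-5-methylidenehex-1-en-3-one | C=CC(=O)C(C)(C)C(=C)CS(=O)(=O)c1ccccc1
F2 | step 6 | (4R)-4-hydroxy-3,3-dimethyl-2-methylidenecyclohexan-1-one | C=C1C(=O)CC[C@@H](O)C1(C)C
F3 | step 6 | (1R)-2,2-dimethyl-3-methylidene-4-oxocyclohexyl trifluoromethanesulfonate | C=C1C(=O)CC[C@@H](OS(=O)(=O)C(F)(F)F)C1(C)C
F0 | step 11 | none | none
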